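The earlier runs and the new flask stem from a simulated flask with made-up constants, and the scatter is random.

The trap in a loading is that mol% reads like a fixed dose, while what the flask has is moles per litre. Thursday's run held 0.085 M free monomer at 10 mol% initiator, and Tuesday's run held twice the free monomer at half the loading, both at 4 °C. Yet after 30.0 min they read 57.4 % and 60.5 % monomer in chains. The charges look different and the curves do not, until the free monomer is multiplied by the loading:

| setting | Thursday's | Sunday's | Tuesday's | spring | autumn | summer |
|---|---|---|---|---|---|---|
| free monomer | 0.085 M | 0.34 M | 0.17 M | 0.17 M | 0.17 M | 0.17 M |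
| initiator | 10 mol% | 10 mol% | 5 mol% | 10 mol% | 10 mol% | 10 mol% |
| temperature | 4 °C | 12 °C | 4 °C | 0 °C |  | 15 °C |
| remark | run made earlier | run made earlier | run made earlier |  | at 15 °C until 10 min, from then on at 0 °C |  |
| time |  |  |  | 50 min | 50 min | 50 min |

- Thursday's (time / min: monomer in chains / %): 2.50: 18.3; 4.00: 22.6; 6.00: 30.4; 10.0: 38.1; 20.0: 51.4; 30.0: 57.4
- Sunday's (time / min: monomer in chains / %): 1.33: 45.3; 2.00: 57.8; 3.00: 68.4; 6.00: 78.2; 12.0: 71.3; 15.0: 67.6
- Tuesday's (time / min: monomer in chains / %): 6.00: 27.1; 12.0: 42.3; 20.0: 54.1; 25.0: 59.7; 30.0: 60.5

(readings scatter by 0.5 percentage points)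

- the earlier runs were read with a standard deviation of 0.5 percentage points

Thursday's run: 0.085 M × 10 mol% = 0.00850 M

Tuesday's run: 0.17 M × 5 mol% = 0.00850 M

Spring, autumn, summer: 0.17 M × 10 mol% = 0.0170 M

I carried forward this initiator per litre. Because it is equal in the two cold runs, I took it as what keeps their pace together. Spring, autumn and summer share 0.0170 M, twice that of the cold runs, so I looked to temperature for what separates them. Sunday's run, at 12 °C, read 78.2 % at 6.00 min but less by 15.0 min, 67.6 %, so monomer in chains fell again in that run, and I expected spring, at 0 °C, to lead.

- which flask leads in amount of monomer in chains, in percent of the free monomer charged ("all alike" within 1.5 percentage points) (spring / autumn / summer / all alike)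
- how much monomer in chains is there at the end, in percent of the free monomer charged: spring
- how much monomer in chains is there at the end, in percent of the free monomer charged: autumn
- how much monomer in chains is there at the end, in percent of the free monomer charged: summer

The forecast named spring, with 67 % for spring, 55 % for autumn and 26 % for summer, reasoning that “chains form reversibly and also drain slowly to something else”.

The flasks gave 72.3 % in spring, 59.8 % in autumn and 51.9 % in summer, so spring led, and the forecast's summer was low by 26 points.

    free monomer + living end → monomer in chains + living end, rate k1*[living end]*[free monomer] (k = 4.20 M⁻¹ min⁻¹, Ea = 62.0 kJ mol⁻¹)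
    monomer in chains ⇌ isomer of the product (K = 1.10, k = 0.00700 min⁻¹, Ea = 92.0 kJ mol⁻¹, ΔH = −15.0 kJ mol⁻¹)
    free monomer + initiator → living end + monomer in chains (k = 41.0 M⁻¹ min⁻¹, Ea = 46.0 kJ mol⁻¹)
    monomer in chains + living end → free monomer + living end, rate k4*[living end] as long as [monomer in chains] is above zero (k = 0.0450 min⁻¹, Ea = 71.0 kJ mol⁻¹)
    (constants at 0 °C)

The living end stood at 0.0170 M in summer at 50.0 min and at 0.0170 M in autumn at 10.0 min, the 0.0170 M reckoned from the charge, with summer's initiator at 0 % of its charge. In summer, monomer in chains and isomer of the product relaxed with a half-life of 5.27 min, shorter than the 50 min of the run, and reading summer at 500 min instead moved the answer from 51.9 % to 51.8 %.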